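**Plan**

1. Numbering: C1 (alkyne CH) to C15 (ethyl CH3). The tetrahydropyran is O–C6–C7–C8–C9–C10 and the oxocane O–C7–C8–C9–C10–C11–C12–C13; together they form a 2,7-dioxabicyclo[4.2.2]decane with bridgeheads C7 and C10.
2. Cuts: first C12–Br (from the alcohol) and the enyne (C1–C2 homologation, C3=C4 metathesis, C4–C5 coupling). Then C10–C11 and the pyran O–C6 bond together, which opens both rings to an acyclic ether. Then the C7–O–C13 ether, C8–C9 and the allylsilane carbons.
3. Forward: the C5–C10 chain comes from a four-carbon bis-epoxide and an acetylide, is etherified with the C12–C15 ester, the ester becomes an allylsilane (which supplies C11) and the alkyne an α-bromo aldehyde. The tetrahydropyran and then the oxocane arise in one operation; C12 and the side chain follow.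
4. Enabling feature: the C10 aldehyde oxygen lies five atoms from the oxirane carbon C6 (6-exo). C7, next to C6 and 1,4 to C10 in the pyran so formed, holds through its oxygen a four-atom arm ending in nucleophilic C11, which can reach cationic C10 only across the ring, cis to C7–O.
5. Stereochemistry: C6 and C7 from the (2S,3S)-bis-epoxide (C6 inverted when the pyran closes); C13 from methyl (S)-2-hydroxybutanoate with inversion; C9 by enamine catalysis; C10 by the tether; C12 by reduction anti to ethyl, then SN2 inversion; C3=C4 (E) by cross-metathesis.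

Key step: step 8

Remark: (2S,3S)-1,2:3,4-diepoxybutane (L-tartaric acid series) is taken as a purchasable reagent; it is used in excess in step 1 and the surplus recovered.

**Route**

Step 1
Reactants: 1 (2S,2'S)-2,2'-bioxirane [(2S,3S)-1,2:3,4-diepoxybutane]; 2 ethynyltrimethylsilane
Product: 4 (1S)-1-[(2S)-oxiran-2-yl]-4-(trimethylsilyl)but-3-yn-1-ol, via lithium (trimethylsilyl)acetylide 3 (not isolated)
Conditions: 2, n-BuLi, THF, −78 °C; then BF3·OEt2, 1 (1.5 equiv), −78 °C; then H2O
Reagents that add atoms: none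
Why: BF3-mediated SN2 alkynylation of one oxirane of the C2-symmetric bis-epoxide at a terminal carbon leaves both stereocentres untouched, so the (S)-carbinol and the (S)-oxirane of 4 come straight from the reagent, either terminus gives the same product, and the excess of bis-epoxide should keep double opening low.

Step 2
Reactants: 5 methyl (2S)-2-hydroxybutanoate
Product: 6 methyl (2S)-2-{[(trifluoromethyl)sulfonyl]oxy}butanoate
Conditions: (CF3SO2)2O, 2,6-lutidine, CH2Cl2, −78 → 0 °C; short silica plug, used at once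
Reagents that add atoms: trifluoromethanesulfonic anhydride, O=S(=O)(OS(=O)(=O)C(F)(F)F)C(F)(F)F
Why: O-Sulfonylation of the α-hydroxy ester (triflate formation) proceeds with retention at carbon and provides the secondary leaving group for an invertive etherification.

Step 3
Reactants: 4 (1S)-1-[(2S)-oxiran-2-yl]-4-(trimethylsilyl)but-3-yn-1-ol; 6 methyl (2S)-2-{[(trifluoromethyl)sulfonyl]oxy}butanoate
Product: 8 methyl (2R)-2-{[(1S)-1-[(2S)-oxiran-2-yl]-4-(trimethylsilyl)but-3-yn-1-yl]oxy}butanoate, via sodium alkoxide 7 (not isolated)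
Conditions: 4, NaN(SiMe3)2, THF, −78 °C; then 6, −78 → −20 °C
Reagents that add atoms: none
Why: Williamson etherification in which the alkoxide displaces the α-triflyloxy ester by SN2 with inversion, turning the (S)-triflate into the (R)-configured C13 ether centre, the alkoxide being formed and alkylated below −20 °C so that Payne rearrangement of the epoxy alkoxide and E2 loss of triflic acid should stay minor.

Step 4
Reactants: 8 methyl (2R)-2-{[(1S)-1-[(2S)-oxiran-2-yl]-4-(trimethylsilyl)but-3-yn-1-yl]oxy}butanoate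
Product: 10 (2S)-2-[(1S)-1-{[(3R)-2-[(trimethylsilyl)methyl]pent-1-en-3-yl]oxy}-4-(trimethylsilyl)but-3-yn-1-yl]oxirane, via bis(silylmethyl) carbinol 9 (not isolated)
Conditions: Me3SiCH2MgCl (4 equiv), CeCl3 (4 equiv), THF, −78 → 0 °C; then SiO2, CH2Cl2, rt
Reagents that add atoms: (trimethylsilyl)methylmagnesium chloride, C[Si](C)(C)C[Mg]Cl
Why: Cerium-mediated double addition of the (trimethylsilyl)methyl nucleophile to the ester followed by acid-promoted Peterson elimination is the standard conversion of an ester into a 2-substituted allylsilane, and the weakly basic organocerium reagent should spare the C13 stereocentre, the oxirane and the silylalkyne.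

Step 5
Reactants: 10 (2S)-2-[(1S)-1-{[(3R)-2-[(trimethylsilyl)methyl]pent-1-en-3-yl]oxy}-4-(trimethylsilyl)but-3-yn-1-yl]oxirane
Product: 11 (2S)-2-[(1S)-1-{[(3R)-2-[(trimethylsilyl)methyl]pent-1-en-3-yl]oxy}but-3-yn-1-yl]oxirane
Conditions: K2CO3, MeOH, rt
Reagents that add atoms: none
Why: Base-mediated methanolysis (protodesilylation) cleaves only the sp-carbon–silicon bond, the allylsilane and the oxirane being inert to carbonate in methanol.

Step 6
Reactants: 11 (2S)-2-[(1S)-1-{[(3R)-2-[(trimethylsilyl)methyl]pent-1-en-3-yl]oxy}but-3-yn-1-yl]oxirane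
Product: 13 (4S)-4-[(2S)-oxiran-2-yl]-4-{[(3R)-2-[(trimethylsilyl)methyl]pent-1-en-3-yl]oxy}butanal, via alkenylborane 12 (not isolated)
Conditions: (Me2CHCHMe)2BH [from BH3·THF and 2-methylbut-2-ene], THF, 0 °C; then H2O2, aq NaOAc, 0 °C → rt
Reagents that add atoms: hydrogen peroxide, OO
Why: Anti-Markovnikov hydroboration–oxidation of the terminal alkyne with a hindered dialkylborane stops at the (E)-alkenylborane and gives the aldehyde directly, the 1,1-disubstituted allylsilane alkene reacting far more slowly with this reagent.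

Step 7
Reactants: 13 (4S)-4-[(2S)-oxiran-2-yl]-4-{[(3R)-2-[(trimethylsilyl)methyl]pent-1-en-3-yl]oxy}butanal
Product: 14 (2S,4S)-2-bromo-4-[(2S)-oxiran-2-yl]-4-{[(3R)-2-[(trimethylsilyl)methyl]pent-1-en-3-yl]oxy}butanal
Conditions: (2R,5R)-2,5-diphenylpyrrolidine (20 mol %), 4,4-dibromo-2,6-di-tert-butylcyclohexa-2,5-dienone, PhCO2H (20 mol %), H2O (2 equiv), CH2Cl2/pentane, −40 °C; cold aqueous work-up, used crude
Reagents that add atoms: 4,4-dibromo-2,6-di-tert-butylcyclohexa-2,5-dien-1-one, CC(C)(C)C1=CC(Br)(Br)C=C(C(C)(C)C)C1=O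
Why: Enamine-catalysed electrophilic α-bromination of the aldehyde, in which the C2-symmetric pyrrolidine shields one enamine face and should set the (S)-configured C9–Br centre under catalyst control (the antipodal amine would be taken if a model aldehyde showed the opposite sense), the much less nucleophilic allylsilane being expected to survive the mild bromonium donor at −40 °C.

Step 8
Reactants: 14 (2S,4S)-2-bromo-4-[(2S)-oxiran-2-yl]-4-{[(3R)-2-[(trimethylsilyl)methyl]pent-1-en-3-yl]oxy}butanal
Product: 18 [(1S,3R,6R,8R,10S)-10-bromo-3-ethyl-4-methylidene-2,7-dioxabicyclo[4.2.2]decan-8-yl]methanol, via oxocarbenium triflate 15 (not isolated), via anhydro acetal 16 (not isolated), via trimethylsilyl ether 17 (not isolated)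
Conditions: Me3SiOSO2CF3 (0.3 equiv), 2,6-di-tert-butyl-4-methylpyridine (0.2 equiv), CH2Cl2 (0.01 M), −78 → 0 °C; then aq NaHCO3; then citric acid, MeOH/H2O, 0 °C
Reagents that add atoms: none
Why: Proposed new method: Me3SiOSO2CF3 silylates the oxirane oxygen, the aldehyde oxygen opens it at C6 (SN2, inversion) to give the 2-bromopyranyl oxocarbenium ion 15, which may rest reversibly as the anhydro acetal 16, and the 2-(silylmethyl)allyl group hung on the C7 oxygen then adds through its CH2 terminus (C11) to C10 with release of the silyl triflate, so that a catalytic amount of it isomerises 14 to silyl ether 17. The closest known reaction types are the acid-induced cyclisation of δ,ε-epoxy carbonyl compounds to cyclic oxocarbenium ions and 6,8-dioxabicyclo[3.2.1]octane acetals, and the Hosomi–Sakurai substitution of pyranosyl cations (also generated from 1,6-anhydro sugars) by allylsilanes; their union in one operation, with the allylsilane delivered across the pyran ring to close a bridging eight-membered ring, has not been shown. Ring closures: the tetrahydropyran forms by 6-exo-tet opening of the oxirane by oxygen, and the oxocane by attack of the allylsilane alkene (endocyclic to the new ring, 8-endo) on the C10=O+ bond (exocyclic to the new ring), the β-silyl cation collapsing to the exocyclic methylene. Stereocentres: C6 is fixed by stereospecific inversion of the (S)-oxirane carbon, and C10 by the tether, which can reach the cation only on the face cis to the C7 oxygen through a boat-like pyranyl cation, a face that is also anti to the C9 bromine. The selectivity needed is oxygen before carbon attack on the activated oxirane and 6-exo before 7-endo opening: the carbonyl lone pair lies five atoms from C6 and participates anchimerically, whereas the allylsilane is a weaker nucleophile toward this β-alkoxy-substituted secondary carbon and the primary C5 is reached only through a seven-membered transition state. Re-ionisation of 16 at its five-membered-ring C–O bond to the pyranyl cation follows the behaviour of 1,6-anhydro sugars, and the hindered pyridine removes adventitious acid so that enolisation at C9 and protodesilylation should stay minor.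

Step 9
Reactants: 18 [(1S,3R,6R,8R,10S)-10-bromo-3-ethyl-4-methylidene-2,7-dioxabicyclo[4.2.2]decan-8-yl]methanol
Product: 19 (1S,3R,6R,8R,10S)-10-bromo-3-ethyl-8-(hydroxymethyl)-2,7-dioxabicyclo[4.2.2]decan-4-one
Conditions: O3, CH2Cl2/MeOH, −78 °C; then PPh3, −78 °C → rt
Reagents that add atoms: ozone, [O-][O+]=O
Why: Ozonolysis of the only alkene, the exocyclic methylene, with reductive work-up reveals the C12 ketone without touching the secondary bromide or the adjacent C13 stereocentre.

Step 10
Reactants: 19 (1S,3R,6R,8R,10S)-10-bromo-3-ethyl-8-(hydroxymethyl)-2,7-dioxabicyclo[4.2.2]decan-4-one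
Product: 20 (1S,3R,4R,6R,8R,10S)-10-bromo-3-ethyl-8-(hydroxymethyl)-2,7-dioxabicyclo[4.2.2]decan-4-ol
Conditions: LiBH(s-Bu)3 (3 equiv), THF, −78 °C; then H2O
Reagents that add atoms: none
Why: Hydride reduction of the α-alkoxy ketone by the bulky trialkylborohydride from the flank of the four-atom bridge anti to the C13 ethyl group (the two flanks being otherwise nearly equivalent in this bicycle) should give the (4R)-alcohol with hydroxyl cis to ethyl, as needed for the later invertive bromination.

Step 11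
Reactants: 20 (1S,3R,4R,6R,8R,10S)-10-bromo-3-ethyl-8-(hydroxymethyl)-2,7-dioxabicyclo[4.2.2]decan-4-ol
Product: 22 (1S,3R,4R,6R,8R,10S)-10-bromo-3-ethyl-8-(prop-2-en-1-yl)-2,7-dioxabicyclo[4.2.2]decan-4-ol, via primary triflate 21 (not isolated)
Conditions: (CF3SO2)2O (1.05 equiv), 2,6-lutidine, CH2Cl2, −78 °C; then CH2=CHMgBr (5 equiv), CuI (20 mol %), THF, −78 → −20 °C
Reagents that add atoms: vinylmagnesium bromide, C=C[Mg]Br
Why: Chemoselective triflation of the primary hydroxyl followed by copper-catalysed SN2 cross-coupling of the β-alkoxy primary triflate with the vinyl Grignard reagent installs C3–C4 as an allyl group, no stereocentre being involved.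

Step 12
Reactants: 22 (1S,3R,4R,6R,8R,10S)-10-bromo-3-ethyl-8-(prop-2-en-1-yl)-2,7-dioxabicyclo[4.2.2]decan-4-ol
Product: 23 (1S,3R,4S,6R,8R,10S)-4,10-dibromo-3-ethyl-8-(prop-2-en-1-yl)-2,7-dioxabicyclo[4.2.2]decane
Conditions: CBr4, P(n-C8H17)3, PhMe, 70 °C
Reagents that add atoms: carbon tetrabromide, BrC(Br)(Br)Br
Why: Appel-type bromination through the alkoxyphosphonium salt replaces the secondary hydroxyl by bromide in an SN2 sense with inversion, as is usual for the hydroxyl next to the ethyl-bearing carbon of oxocane ethers, and so should set the (4S) bromide trans to ethyl.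

Step 13
Reactants: 23 (1S,3R,4S,6R,8R,10S)-4,10-dibromo-3-ethyl-8-(prop-2-en-1-yl)-2,7-dioxabicyclo[4.2.2]decane
Product: 24 (2E)-4-[(1S,3R,4S,6R,8R,10S)-4,10-dibromo-3-ethyl-2,7-dioxabicyclo[4.2.2]decan-8-yl]but-2-enal
Conditions: (E)-but-2-enal (10 equiv), second-generation Grubbs catalyst RuCl2(=CHPh)(PCy3)(H2IMes) (5 mol %), CH2Cl2, 40 °C
Reagents that add atoms: (E)-but-2-enal, C/C=C/C=O
Why: Olefin cross-metathesis of the terminal allyl group with excess crotonaldehyde should give the conjugated enal with the thermodynamically preferred E geometry, which fixes the C3=C4 double bond.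

Step 14
Reactants: 24 (2E)-4-[(1S,3R,4S,6R,8R,10S)-4,10-dibromo-3-ethyl-2,7-dioxabicyclo[4.2.2]decan-8-yl]but-2-enal
Product: 25 (1S,3R,4S,6R,8R,10S)-4,10-dibromo-3-ethyl-8-[(2E)-pent-2-en-4-yn-1-yl]-2,7-dioxabicyclo[4.2.2]decane
Conditions: Me3SiCHN2, LiN(i-Pr)2, THF, −78 °C; then 24, −78 → 0 °C
Reagents that add atoms: (trimethylsilyl)diazomethane, C[Si](C)(C)C=[N+]=[N-]
Why: Colvin rearrangement, in which the lithiated silyldiazomethane adds to the enal, silanolate is lost in a Peterson-type step and the alkylidene carbene undergoes 1,2-hydride shift with loss of N2, should give the terminal alkyne at low temperature without base damage to the two secondary bromides and so complete the (E)-enyne.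

**Compound list**

1 | (2S,2'S)-2,2'-bioxirane [(2S,3S)-1,2:3,4-diepoxybutane] | C1O[C@@H]1[C@@H]2CO2 | starting material
2 | ethynyltrimethylsilane | C#C[Si](C)(C)C | starting material
3 | lithium (trimethylsilyl)acetylide | [Li]C#C[Si](C)(C)C | intermediate
4 | (1S)-1-[(2S)-oxiran-2-yl]-4-(trimethylsilyl)but-3-yn-1-ol | C[Si](C)(C)C#CC[C@H](O)[C@@H]1CO1 | intermediate
5 | methyl (2S)-2-hydroxybutanoate | CC[C@H](O)C(=O)OC | starting material
6 | methyl (2S)-2-{[(trifluoromethyl)sulfonyl]oxy}butanoate | CC[C@H](OS(=O)(=O)C(F)(F)F)C(=O)OC | intermediate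
7 | sodium (1S)-1-[(2S)-oxiran-2-yl]-4-(trimethylsilyl)but-3-yn-1-olate | C[Si](C)(C)C#CC[C@H]([O-])[C@@H]1CO1.[Na+] | intermediate
8 | methyl (2R)-2-{[(1S)-1-[(2S)-oxiran-2-yl]-4-(trimethylsilyl)but-3-yn-1-yl]oxy}butanoate | CC[C@@H](O[C@@H](CC#C[Si](C)(C)C)[C@@H]1CO1)C(=O)OC | intermediate
9 | (3R)-3-{[(1S)-1-[(2S)-oxiran-2-yl]-4-(trimethylsilyl)but-3-yn-1-yl]oxy}-1-(trimethylsilyl)-2-[(trimethylsilyl)methyl]pentan-2-ol | CC[C@@H](O[C@@H](CC#C[Si](C)(C)C)[C@@H]1CO1)C(O)(C[Si](C)(C)C)C[Si](C)(C)C | intermediate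
10 | (2S)-2-[(1S)-1-{[(3R)-2-[(trimethylsilyl)methyl]pent-1-en-3-yl]oxy}-4-(trimethylsilyl)but-3-yn-1-yl]oxirane | CC[C@@H](O[C@@H](CC#C[Si](C)(C)C)[C@@H]1CO1)C(=C)C[Si](C)(C)C | intermediate
11 | (2S)-2-[(1S)-1-{[(3R)-2-[(trimethylsilyl)methyl]pent-1-en-3-yl]oxy}but-3-yn-1-yl]oxirane | CC[C@@H](O[C@@H](CC#C)[C@@H]1CO1)C(=C)C[Si](C)(C)C | intermediate
12 | bis(3-methylbutan-2-yl){(1E,4S)-4-[(2S)-oxiran-2-yl]-4-{[(3R)-2-[(trimethylsilyl)methyl]pent-1-en-3-yl]oxy}but-1-en-1-yl}borane | CC[C@@H](O[C@@H](C/C=C/B(C(C)C(C)C)C(C)C(C)C)[C@@H]1CO1)C(=C)C[Si](C)(C)C | intermediate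
13 | (4S)-4-[(2S)-oxiran-2-yl]-4-{[(3R)-2-[(trimethylsilyl)methyl]pent-1-en-3-yl]oxy}butanal | CC[C@@H](O[C@@H](CCC=O)[C@@H]1CO1)C(=C)C[Si](C)(C)C | intermediate
14 | (2S,4S)-2-bromo-4-[(2S)-oxiran-2-yl]-4-{[(3R)-2-[(trimethylsilyl)methyl]pent-1-en-3-yl]oxy}butanal | CC[C@@H](O[C@@H](C[C@H](Br)C=O)[C@@H]1CO1)C(=C)C[Si](C)(C)C | intermediate
15 | (2R,3S,5S)-5-bromo-3-{[(3R)-2-[(trimethylsilyl)methyl]pent-1-en-3-yl]oxy}-2-{[(trimethylsilyl)oxy]methyl}-2,3,4,5-tetrahydropyrylium trifluoromethanesulfonate | CC[C@@H](O[C@H]1C[C@H](Br)C=[O+][C@@H]1CO[Si](C)(C)C)C(=C)C[Si](C)(C)C.[O-]S(=O)(=O)C(F)(F)F | intermediate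
16 | (1R,2S,4S,5R)-4-bromo-2-{[(3R)-2-[(trimethylsilyl)methyl]pent-1-en-3-yl]oxy}-6,8-dioxabicyclo[3.2.1]octane | CC[C@@H](O[C@H]1C[C@H](Br)[C@@H]2OC[C@H]1O2)C(=C)C[Si](C)(C)C | intermediate
17 | {[(1S,3R,6R,8R,10S)-10-bromo-3-ethyl-4-methylidene-2,7-dioxabicyclo[4.2.2]decan-8-yl]methoxy}trimethylsilane | C[Si](C)(C)OC[C@H]1O[C@@H]2CC(=C)[C@@H](CC)O[C@H]1C[C@@H]2Br | intermediate
18 | [(1S,3R,6R,8R,10S)-10-bromo-3-ethyl-4-methylidene-2,7-dioxabicyclo[4.2.2]decan-8-yl]methanol | OC[C@H]1O[C@@H]2CC(=C)[C@@H](CC)O[C@H]1C[C@@H]2Br | intermediate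
19 | (1S,3R,6R,8R,10S)-10-bromo-3-ethyl-8-(hydroxymethyl)-2,7-dioxabicyclo[4.2.2]decan-4-one | OC[C@H]1O[C@@H]2CC(=O)[C@@H](CC)O[C@H]1C[C@@H]2Br | intermediate
20 | (1S,3R,4R,6R,8R,10S)-10-bromo-3-ethyl-8-(hydroxymethyl)-2,7-dioxabicyclo[4.2.2]decan-4-ol | OC[C@H]1O[C@@H]2C[C@@H](O)[C@@H](CC)O[C@H]1C[C@@H]2Br | intermediate
21 | [(1S,3R,4R,6R,8R,10S)-10-bromo-3-ethyl-4-hydroxy-2,7-dioxabicyclo[4.2.2]decan-8-yl]methyl trifluoromethanesulfonate | O=S(=O)(OC[C@H]1O[C@@H]2C[C@@H](O)[C@@H](CC)O[C@H]1C[C@@H]2Br)C(F)(F)F | intermediate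
22 | (1S,3R,4R,6R,8R,10S)-10-bromo-3-ethyl-8-(prop-2-en-1-yl)-2,7-dioxabicyclo[4.2.2]decan-4-ol | C=CC[C@H]1O[C@@H]2C[C@@H](O)[C@@H](CC)O[C@H]1C[C@@H]2Br | intermediate
23 | (1S,3R,4S,6R,8R,10S)-4,10-dibromo-3-ethyl-8-(prop-2-en-1-yl)-2,7-dioxabicyclo[4.2.2]decane | C=CC[C@H]1O[C@@H]2C[C@H](Br)[C@@H](CC)O[C@H]1C[C@@H]2Br | intermediate
24 | (2E)-4-[(1S,3R,4S,6R,8R,10S)-4,10-dibromo-3-ethyl-2,7-dioxabicyclo[4.2.2]decan-8-yl]but-2-enal | O=C/C=C/C[C@H]1O[C@@H]2C[C@H](Br)[C@@H](CC)O[C@H]1C[C@@H]2Br | intermediate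
25 | (1S,3R,4S,6R,8R,10S)-4,10-dibromo-3-ethyl-8-[(2E)-pent-2-en-4-yn-1-yl]-2,7-dioxabicyclo[4.2.2]decane | C#C/C=C/C[C@H]1O[C@@H]2C[C@H](Br)[C@@H](CC)O[C@H]1C[C@@H]2Br | target

**Step count and risks**

Total step count: 14. Longest linear sequence: 13 steps (steps 1 and 3 to 14; step 2 prepares triflate 6).

Most uncertain is step 8, the proposed cascade. The allylsilane may attack the activated oxirane carbon in place of the aldehyde oxygen, or the pyranyl cation may be lost by elimination before the eight-membered ring closes. The fallback divides the event into two stages of known type. Setting out from 14, pyridinium p-toluenesulfonate in CH2Cl2, toward which an allylsilane is inert, should give the anhydro acetal 16 by the classical cycloacetalisation of δ,ε-epoxy carbonyl compounds, and 16 is isolated. Its opening with TiCl4 in CH2Cl2 at −78 → −30 °C, the established Hosomi–Sakurai substitution of 6,8-dioxabicyclo[3.2.1]octane acetals and 1,6-anhydro sugars, then gives after aqueous work-up the alcohol 18, where the route is rejoined. This fallback makes no compound outside the compound list (F0).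

Second is step 7. The bromonium donor may be consumed by the allylsilane, and the α-bromo aldehyde may lose configuration while it accumulates. The fallback keeps the allylsilane latent during the bromination. It sets out from carbinol 9, which is isolated instead of being eliminated on silica. K2CO3 in MeOH should give the terminal alkyne (3R)-3-{[(1S)-1-[(2S)-oxiran-2-yl]but-3-yn-1-yl]oxy}-1-(trimethylsilyl)-2-[(trimethylsilyl)methyl]pentan-2-ol F1. Hydroboration with (Me2CHCHMe)2BH gives the (E)-alkenylborane F2 (not isolated), and H2O2/NaOAc the aldehyde (4S)-4-{[(3R)-2-hydroxy-1-(trimethylsilyl)-2-[(trimethylsilyl)methyl]pentan-3-yl]oxy}-4-[(2S)-oxiran-2-yl]butanal F3. The same amine-catalysed bromination then gives (2S,4S)-2-bromo-4-{[(3R)-2-hydroxy-1-(trimethylsilyl)-2-[(trimethylsilyl)methyl]pentan-3-yl]oxy}-4-[(2S)-oxiran-2-yl]butanal F4, whose β-hydroxysilane is no π-nucleophile. Acid-promoted Peterson elimination under the silyl triflate of step 8 then releases 14 in the flask of the cascade, where the route is rejoined.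

Third is step 12. In the bridged ring, ionisation of the alkoxyphosphonium intermediate with participation of a ring oxygen (ring contraction) or elimination may outrun SN2 displacement at 70 °C. The fallback separates activation from displacement. Setting out from 22, ClCH2SO2Cl and pyridine in CH2Cl2 at 0 °C should give (1S,3R,4R,6R,8R,10S)-10-bromo-3-ethyl-8-(prop-2-en-1-yl)-2,7-dioxabicyclo[4.2.2]decan-4-yl chloromethanesulfonate F5. LiBr in DMF at 40 °C then displaces this better nucleofuge with inversion and returns to 23.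

Further compounds
F0 | step 8 | none | none
F1 | step 7 | (3R)-3-{[(1S)-1-[(2S)-oxiran-2-yl]but-3-yn-1-yl]oxy}-1-(trimethylsilyl)-2-[(trimethylsilyl)methyl]pentan-2-ol | CC[C@@H](O[C@@H](CC#C)[C@@H]1CO1)C(O)(C[Si](C)(C)C)C[Si](C)(C)C
F2 | step 7 | (3R)-3-{[(1S,3E)-4-[bis(3-methylbutan-2-yl)boranyl]-1-[(2S)-oxiran-2-yl]but-3-en-1-yl]oxy}-1-(trimethylsilyl)-2-[(trimethylsilyl)methyl]pentan-2-ol | CC[C@@H](O[C@@H](C/C=C/B(C(C)C(C)C)C(C)C(C)C)[C@@H]1CO1)C(O)(C[Si](C)(C)C)C[Si](C)(C)C
F3 | step 7 | (4S)-4-{[(3R)-2-hydroxy-1-(trimethylsilyl)-2-[(trimethylsilyl)methyl]pentan-3-yl]oxy}-4-[(2S)-oxiran-2-yl]butanal | CC[C@@H](O[C@@H](CCC=O)[C@@H]1CO1)C(O)(C[Si](C)(C)C)C[Si](C)(C)C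
F4 | step 7 | (2S,4S)-2-bromo-4-{[(3R)-2-hydroxy-1-(trimethylsilyl)-2-[(trimethylsilyl)methyl]pentan-3-yl]oxy}-4-[(2S)-oxiran-2-yl]butanal | CC[C@@H](O[C@@H](C[C@H](Br)C=O)[C@@H]1CO1)C(O)(C[Si](C)(C)C)C[Si](C)(C)C
F5 | step 12 | (1S,3R,4R,6R,8R,10S)-10-bromo-3-ethyl-8-(prop-2-en-1-yl)-2,7-dioxabicyclo[4.2.2]decan-4-yl chloromethanesulfonate | C=CC[C@H]1O[C@@H]2C[C@@H](OS(=O)(=O)CCl)[C@@H](CC)O[C@H]1C[C@@H]2Br
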